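**Retrosynthetic overview**

1. The strategy rests on the six-membered 1,2-dioxane whose O–O unit spans C8 and C11 of the 14-membered carbocycle: the C7 acetoxy group is anti to the C8–O bond and C11 is allylic to C12=C13, the imprint of a 7,8-epoxide opened at C8 and of a C11–C12–C13 allyl cation trapped at C11. Both dioxane C–O bonds are therefore cut back to H2O2 and the epoxy allylic alcohol 25 (transannular double alkylation).
2. 25 comes from iodo aldehyde 23 by C12–C13 Nozaki–Hiyama–Kishi macrocyclisation; its epoxide comes from Shi epoxidation of C7=C8 in lactone 20.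
3. 20 comes from C1–C2 bond formation by asymmetric allylboration–lactonisation of iodo trienal 13 (from farnesol) with the ester-bearing allylboronate 18 (from a Morita–Baylis–Hillman adduct of 14 and 15).
4. Ring order: γ-lactone, then the temporary epoxide, then the 14-membered carbocycle, then the 1,2-dioxane; acetylation of the C7 hydroxyl comes last.

Key step: step 18

Remark on numbering: carbon atoms carry cembrane numbers (ring C1–C14; C15=C17 methylene and C16 carbonyl of the lactone, lactone oxygen on C2; methyls C18, C19, C20 on C4, C8, C12).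
Assumption on the chemistry: (R)-TRIP is taken as the acid enantiomer that sends the allyl unit to the Re face of the enal (2S), and the L-series Shi ketone as the one that gives the (7S,8S)-epoxide (mirror image of the sense of the D-fructose-derived ketone on E-trisubstituted alkenes). Each sense would be confirmed on a model and the other catalyst enantiomer used if needed.

**Route**

Step 1
Reactants: 1 (2E,6E)-farnesol
Product: 2 (2E,6E)-farnesyl tert-butyldiphenylsilyl ether
Conditions: TBDPSCl, imidazole, CH2Cl2, 0 °C to rt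
Reagents that add atoms: tert-butyl(chloro)diphenylsilane, CC(C)(C)[Si](Cl)(c1ccccc1)c1ccccc1
Why: Imidazole-promoted silylation of the primary allylic alcohol gives an ether that should survive base, periodate, organolithium and zirconium reagents until step 8.

Step 2
Reactants: 2 (2E,6E)-farnesyl tert-butyldiphenylsilyl ether
Product: 3 (2E,6E)-10-bromo-11-hydroxy-10,11-dihydrofarnesyl tert-butyldiphenylsilyl ether (racemic at C10)
Conditions: NBS, THF–H2O, 0 °C
Reagents that add atoms: N-bromosuccinimide, O=C1CCC(=O)N1Br; water, O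
Why: Bromohydrin formation in aqueous THF should select the terminal, most exposed trisubstituted alkene of the polyprenyl chain (the 2,3-alkene is deactivated by the allylic oxygen), with Markovnikov delivery of OH to the tertiary carbon; the racemic centre is excised in step 4.

Step 3
Reactants: 3 (2E,6E)-10-bromo-11-hydroxy-10,11-dihydrofarnesyl tert-butyldiphenylsilyl ether
Product: 4 (2E,6E)-10,11-epoxy-10,11-dihydrofarnesyl tert-butyldiphenylsilyl ether (racemic)
Conditions: K2CO3, MeOH, rt
Reagents that add atoms: none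
Why: Intramolecular Williamson closure of the bromohydrin alkoxide gives the terminal epoxide.

Step 4
Reactants: 4 (2E,6E)-10,11-epoxy-10,11-dihydrofarnesyl tert-butyldiphenylsilyl ether
Product: 6 (4E,8E)-10-[(tert-butyldiphenylsilyl)oxy]-4,8-dimethyldeca-4,8-dienal, via vicinal diol 5 (not isolated)
Conditions: H5IO6, THF–Et2O, 0 °C
Reagents that add atoms: none
Why: Periodic acid hydrates the epoxide and cleaves the resulting glycol (Malaprade cleavage), releasing acetone and the trisnor aldehyde (C11) without touching the internal alkenes.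

Step 5
Reactants: 6 (4E,8E)-10-[(tert-butyldiphenylsilyl)oxy]-4,8-dimethyldeca-4,8-dienal
Product: 7 tert-butyl{[(2E,6E)-11,11-dibromo-3,7-dimethylundeca-2,6,10-trien-1-yl]oxy}diphenylsilane
Conditions: CBr4, PPh3, Et3N, CH2Cl2, 0 °C
Reagents that add atoms: carbon tetrabromide, BrC(Br)(Br)Br
Why: Corey–Fuchs dibromo-olefination (Wittig reaction of the in situ dibromomethylene ylide) adds the carbon that becomes C12.

Step 6
Reactants: 7 tert-butyl{[(2E,6E)-11,11-dibromo-3,7-dimethylundeca-2,6,10-trien-1-yl]oxy}diphenylsilane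
Product: 9 tert-butyl{[(2E,6E)-3,7-dimethyldodeca-2,6-dien-10-yn-1-yl]oxy}diphenylsilane, via lithium acetylide 8 (not isolated)
Conditions: n-BuLi (2.2 equiv), THF, −78 °C; then MeI, −78 °C to rt
Reagents that add atoms: iodomethane, CI
Why: The second stage of the Corey–Fuchs sequence (bromine–lithium exchange, α-elimination with 1,2-shift, deprotonation) gives the acetylide, which is methylated to bring in C20.

Step 7
Reactants: 9 tert-butyl{[(2E,6E)-3,7-dimethyldodeca-2,6-dien-10-yn-1-yl]oxy}diphenylsilane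
Product: 11 tert-butyl{[(2E,6E,10E)-11-iodo-3,7-dimethyldodeca-2,6,10-trien-1-yl]oxy}diphenylsilane, via alkenylzirconocene chloride 10 (not isolated)
Conditions: Cp2Zr(H)Cl (2.5 equiv), THF, 50 °C; then I2, THF, 0 °C
Reagents that add atoms: iodine, II
Why: Hydrozirconation is a syn addition, and excess reagent with gentle warming should equilibrate zirconium to the less hindered, methyl-bearing carbon, so that iodinolysis with retention gives the (E)-2-iodo-2-alkene (chain cis to methyl); the trisubstituted alkenes do not hydrozirconate.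

Step 8
Reactants: 11 tert-butyl{[(2E,6E,10E)-11-iodo-3,7-dimethyldodeca-2,6,10-trien-1-yl]oxy}diphenylsilane
Product: 12 (2E,6E,10E)-11-iodo-3,7-dimethyldodeca-2,6,10-trien-1-ol
Conditions: TBAF, THF, 0 °C to rt
Reagents that add atoms: none
Why: Fluoride-induced desilylation frees the allylic alcohol and leaves the vinyl iodide intact.

Step 9
Reactants: 12 (2E,6E,10E)-11-iodo-3,7-dimethyldodeca-2,6,10-trien-1-ol
Product: 13 (2E,6E,10E)-11-iodo-3,7-dimethyldodeca-2,6,10-trienal
Conditions: MnO2, CH2Cl2, rt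
Reagents that add atoms: none
Why: MnO2 oxidises only the allylic alcohol and should keep the 2E geometry of the enal.

Step 10
Reactants: 14 3-[(tert-butyldimethylsilyl)oxy]propanal; 15 methyl acrylate
Product: 16 methyl 5-[(tert-butyldimethylsilyl)oxy]-3-hydroxy-2-methylidenepentanoate (racemic)
Conditions: DABCO, 1,4-dioxane–H2O, rt
Reagents that add atoms: none
Why: The Morita–Baylis–Hillman reaction joins C1 (aldehyde carbon) to C15 (acrylate α-carbon); the racemic carbinol centre disappears in step 12.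

Step 11
Reactants: 16 methyl 5-[(tert-butyldimethylsilyl)oxy]-3-hydroxy-2-methylidenepentanoate
Product: 17 methyl 3-acetoxy-5-[(tert-butyldimethylsilyl)oxy]-2-methylidenepentanoate (racemic)
Conditions: Ac2O, pyridine, DMAP (cat.), CH2Cl2, 0 °C
Reagents that add atoms: acetic anhydride, CC(=O)OC(C)=O
Why: Acetylation turns the carbinol into a leaving group for allylic substitution.

Step 12
Reactants: 17 methyl 3-acetoxy-5-[(tert-butyldimethylsilyl)oxy]-2-methylidenepentanoate
Product: 18 methyl (2E)-5-[(tert-butyldimethylsilyl)oxy]-2-[(4,4,5,5-tetramethyl-1,3,2-dioxaborolan-2-yl)methyl]pent-2-enoate (C14 chain cis to CH2B)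
Conditions: Pd2(dba)3 (2.5 mol %), B2pin2, toluene, 50 °C
Reagents that add atoms: bis(pinacolato)diboron, CC1(C)OB(OC1(C)C)B1OC(C)(C)C(C)(C)O1
Why: Palladium-catalysed SN2′ borylation of a Baylis–Hillman acetate (π-allyl formation, acetate-assisted transmetalation, C–B bond formation at the unsubstituted terminus) should give the trisubstituted alkene in its favoured geometry, chain trans to the ester and cis to CH2B.

Step 13
Reactants: 13 (2E,6E,10E)-11-iodo-3,7-dimethyldodeca-2,6,10-trienal; 18 methyl (2E)-5-[(tert-butyldimethylsilyl)oxy]-2-[(4,4,5,5-tetramethyl-1,3,2-dioxaborolan-2-yl)methyl]pent-2-enoate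
Product: 20 (4S,5S)-4-{2-[(tert-butyldimethylsilyl)oxy]ethyl}-5-[(1E,5E,9E)-10-iodo-2,6-dimethylundeca-1,5,9-trien-1-yl]-3-methylideneoxolan-2-one (cis lactone, cembrane 1S,2S), via borate adduct 19 (not isolated)
Conditions: (R)-TRIP phosphoric acid [(R)-3,3′-bis(2,4,6-triisopropylphenyl)-1,1′-binaphthyl-2,2′-diyl hydrogen phosphate] (10 mol %), 4 Å MS, toluene, 0 °C to rt; then PPTS (cat.), CH2Cl2, rt
Reagents that add atoms: none
Why: In the chiral phosphoric acid-catalysed allylboration the acid should bind a boronate oxygen and the formyl hydrogen in a closed six-membered chair transition state and direct the allyl unit to the Re face of the enal (C2 = S), while the C14 chain, cis to CH2B, sits axial so that the syn adduct and hence the cis lactone (C1 = S) result, the borate alkoxide closing onto the methyl ester (lactonisation, completed by PPTS).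

Step 14
Reactants: 20 (4S,5S)-4-{2-[(tert-butyldimethylsilyl)oxy]ethyl}-5-[(1E,5E,9E)-10-iodo-2,6-dimethylundeca-1,5,9-trien-1-yl]-3-methylideneoxolan-2-one
Product: 21 (4S,5S)-4-{2-[(tert-butyldimethylsilyl)oxy]ethyl}-5-[(1E,5S,6S,9E)-5,6-epoxy-10-iodo-2,6-dimethylundeca-1,9-dien-1-yl]-3-methylideneoxolan-2-one (cembrane 7S,8S)
Conditions: L-series Shi ketone (1,2:4,5-di-O-isopropylidene-β-L-erythro-2,3-hexodiulo-2,6-pyranose, from L-sorbose, 30 mol %), KHSO5 (as 2KHSO5·KHSO4·K2SO4), K2CO3, Bu4NHSO4, MeCN–CH2(OMe)2–aqueous buffer (pH about 10), −5 to 0 °C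
Reagents that add atoms: potassium peroxymonosulfate KHSO5, [K+].[O-]S(=O)(=O)OO
Why: In the Shi asymmetric epoxidation the electrophilic chiral dioxirane should pick the only electron-rich alkene, C7=C8 (C3=C4 is deactivated by the allylic lactone oxygen, the others are an acrylate and a vinyl iodide), and through the spiro transition state the L-series ketone should deliver oxygen to the face that gives the (7S,8S)-epoxide.

Step 15
Reactants: 21 (4S,5S)-4-{2-[(tert-butyldimethylsilyl)oxy]ethyl}-5-[(1E,5S,6S,9E)-5,6-epoxy-10-iodo-2,6-dimethylundeca-1,9-dien-1-yl]-3-methylideneoxolan-2-one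
Product: 22 (4S,5S)-5-[(1E,5S,6S,9E)-5,6-epoxy-10-iodo-2,6-dimethylundeca-1,9-dien-1-yl]-4-(2-hydroxyethyl)-3-methylideneoxolan-2-one
Conditions: HF·pyridine, excess pyridine, THF, 0 °C to rt
Reagents that add atoms: none
Why: Pyridine-buffered HF removes the primary silyl ether without opening the trisubstituted epoxide and, unlike basic fluoride, without provoking oxa-Michael addition of the new hydroxyl to the methylene lactone.

Step 16
Reactants: 22 (4S,5S)-5-[(1E,5S,6S,9E)-5,6-epoxy-10-iodo-2,6-dimethylundeca-1,9-dien-1-yl]-4-(2-hydroxyethyl)-3-methylideneoxolan-2-one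
Product: 23 (4S,5S)-5-[(1E,5S,6S,9E)-5,6-epoxy-10-iodo-2,6-dimethylundeca-1,9-dien-1-yl]-3-methylidene-4-(2-oxoethyl)oxolan-2-one
Conditions: Dess–Martin periodinane, NaHCO3, CH2Cl2, 0 °C to rt
Reagents that add atoms: none
Why: Buffered Dess–Martin oxidation gives the C13 aldehyde under neutral conditions that spare the epoxide, the vinyl iodide and the C1 stereocentre.

Step 17
Reactants: 23 (4S,5S)-5-[(1E,5S,6S,9E)-5,6-epoxy-10-iodo-2,6-dimethylundeca-1,9-dien-1-yl]-3-methylidene-4-(2-oxoethyl)oxolan-2-one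
Product: 25 (1S,2S,3E,7S,8S,11E,13RS)-7,8-epoxy-13-hydroxycembra-3,11,15(17)-trien-16,2-olide, via alkenylchromium dichloride 24 (not isolated)
Conditions: CrCl2 (10 equiv), NiCl2 (1 mol % of the CrCl2), degassed DMSO–THF, rt, syringe-pump addition to 2 mM
Reagents that add atoms: none
Why: In the Nozaki–Hiyama–Kishi macrocyclisation nickel activates the vinyl iodide, the alkenyl group passes to chromium with retention of the E geometry and adds only to the aldehyde, closing the 14-membered ring at C12–C13; both C13 epimers are carried on because this centre is erased in step 18.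

Step 18
Reactants: 25 (1S,2S,3E,7S,8S,11E,13RS)-7,8-epoxy-13-hydroxycembra-3,11,15(17)-trien-16,2-olide
Product: 27 (1S,2S,3E,7S,8R,11S,12E)-8,11-epidioxy-7-hydroxycembra-3,12,15(17)-trien-16,2-olide, via hydroxy hydroperoxide 26 (not isolated)
Conditions: anhydrous H2O2 in Et2O (about 30 equiv), HBF4·OEt2 (5 mol %), Et2O–CH2Cl2, −40 °C, then 0 °C; aqueous NaHCO3 quench without reductant
Reagents that add atoms: hydrogen peroxide, OO
Why: Proposed new method: acid makes the 7,8-epoxide and, on warming, the C13 carbinol electrophilic, so that one molecule of H2O2 is alkylated twice: it should open the epoxide from the rear at the tertiary carbon C8 (borderline SN2, inversion) to give 26, whose C8–OOH then traps the C11–C12–C13 allyl cation at C11 with shift of the alkene to C12=C13 (the reverse order, C11 hydroperoxide first and epoxide opening second, leads to the same product). The closest known reaction types are acid-catalysed perhydrolysis of trisubstituted epoxides to β-hydroxy hydroperoxides, 6-exo opening of epoxides by hydroperoxides, SN1 perhydrolysis of allylic alcohols and double alkylation of H2O2 by 1,4-bis-electrophiles. The 1,2-dioxane (O, O, C8, C9, C10, C11) closes transannularly in a six-membered mode, by capture of the allyl terminus C11 (or 6-exo-tet at C8 in the reverse order), whereas bonding to C13 would require an eight-membered ring holding an E alkene. C8 becomes R by inversion of the (8S)-epoxide carbon, C7 is untouched, and C11 (S) with the 12E geometry should follow from the ring itself, because the C7 and C12 arms can span the eight-atom bridge C6–C13 only when they are cis on the dioxane and the allyl unit is transoid; the two C13 epimers converge on ionisation. The step needs attack at C8 rather than C7 (tertiary carbon, six-membered ring), the hydroperoxide rather than the freed C7 hydroxyl or water as nucleophile (large excess of dry H2O2, alpha effect, acid-reversibility of misplaced allylic hydroperoxides) and survival of the alkenes and of the allylic lactone C2–O bond (metal-free acid in a few mol %, low temperature, ether as levelling base).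

Step 19
Reactants: 27 (1S,2S,3E,7S,8R,11S,12E)-8,11-epidioxy-7-hydroxycembra-3,12,15(17)-trien-16,2-olide
Product: 28 (1S,2S,3E,7S,8R,11S,12E)-7-acetoxy-8,11-epidioxycembra-3,12,15(17)-trien-16,2-olide (CNP0238885.7)
Conditions: Ac2O, pyridine, 0 °C
Reagents that add atoms: acetic anhydride, CC(=O)OC(C)=O
Why: Acetylation of the secondary C7 hydroxyl with nothing more basic than pyridine should avoid Kornblum–DeLaMare fragmentation of the peroxide through its C11 hydrogen.

**Compound list**

1 | (2E,6E)-farnesol | OC/C=C(\C)CC/C=C(\C)CCC=C(C)C | starting material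
2 | (2E,6E)-farnesyl tert-butyldiphenylsilyl ether | CC(C)(C)[Si](c1ccccc1)(c1ccccc1)OC/C=C(\C)CC/C=C(\C)CCC=C(C)C | intermediate
3 | (2E,6E)-10-bromo-11-hydroxy-10,11-dihydrofarnesyl tert-butyldiphenylsilyl ether (racemic) | CC(C)(C)[Si](c1ccccc1)(c1ccccc1)OC/C=C(\C)CC/C=C(\C)CCC(Br)C(C)(C)O | intermediate
4 | (2E,6E)-10,11-epoxy-10,11-dihydrofarnesyl tert-butyldiphenylsilyl ether (racemic) | CC(C)(C)[Si](c1ccccc1)(c1ccccc1)OC/C=C(\C)CC/C=C(\C)CCC1OC1(C)C | intermediate
5 | (2E,6E)-10,11-dihydroxy-10,11-dihydrofarnesyl tert-butyldiphenylsilyl ether | CC(C)(C)[Si](c1ccccc1)(c1ccccc1)OC/C=C(\C)CC/C=C(\C)CCC(O)C(C)(C)O | intermediate (not isolated)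
6 | (4E,8E)-10-[(tert-butyldiphenylsilyl)oxy]-4,8-dimethyldeca-4,8-dienal | CC(C)(C)[Si](c1ccccc1)(c1ccccc1)OC/C=C(\C)CC/C=C(\C)CCC=O | intermediate
7 | tert-butyl{[(2E,6E)-11,11-dibromo-3,7-dimethylundeca-2,6,10-trien-1-yl]oxy}diphenylsilane | CC(C)(C)[Si](c1ccccc1)(c1ccccc1)OC/C=C(\C)CC/C=C(\C)CCC=C(Br)Br | intermediate
8 | [(5E,9E)-11-[(tert-butyldiphenylsilyl)oxy]-5,9-dimethylundeca-5,9-dien-1-yn-1-yl]lithium | CC(C)(C)[Si](c1ccccc1)(c1ccccc1)OC/C=C(\C)CC/C=C(\C)CCC#C[Li] | intermediate (not isolated)
9 | tert-butyl{[(2E,6E)-3,7-dimethyldodeca-2,6-dien-10-yn-1-yl]oxy}diphenylsilane | CC(C)(C)[Si](c1ccccc1)(c1ccccc1)OC/C=C(\C)CC/C=C(\C)CCC#CC | intermediate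
10 | chlorobis(cyclopentadienyl)[(2E,6E,10E)-12-[(tert-butyldiphenylsilyl)oxy]-6,10-dimethyldodeca-2,6,10-trien-2-yl]zirconium | CC(C)(C)[Si](c1ccccc1)(c1ccccc1)OC/C=C(\C)CC/C=C(\C)CC/C=C(\C)[Zr](Cl)(C1C=CC=C1)C1C=CC=C1 | intermediate (not isolated)
11 | tert-butyl{[(2E,6E,10E)-11-iodo-3,7-dimethyldodeca-2,6,10-trien-1-yl]oxy}diphenylsilane | CC(C)(C)[Si](c1ccccc1)(c1ccccc1)OC/C=C(\C)CC/C=C(\C)CC/C=C(\C)I | intermediate
12 | (2E,6E,10E)-11-iodo-3,7-dimethyldodeca-2,6,10-trien-1-ol | OC/C=C(\C)CC/C=C(\C)CC/C=C(\C)I | intermediate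
13 | (2E,6E,10E)-11-iodo-3,7-dimethyldodeca-2,6,10-trienal | O=C/C=C(\C)CC/C=C(\C)CC/C=C(\C)I | intermediate
14 | 3-[(tert-butyldimethylsilyl)oxy]propanal | O=CCCO[Si](C)(C)C(C)(C)C | starting material
15 | methyl acrylate | C=CC(=O)OC | starting material
16 | methyl 5-[(tert-butyldimethylsilyl)oxy]-3-hydroxy-2-methylidenepentanoate (racemic) | C=C(C(=O)OC)C(O)CCO[Si](C)(C)C(C)(C)C | intermediate
17 | methyl 3-acetoxy-5-[(tert-butyldimethylsilyl)oxy]-2-methylidenepentanoate (racemic) | C=C(C(=O)OC)C(OC(C)=O)CCO[Si](C)(C)C(C)(C)C | intermediate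
18 | methyl (2E)-5-[(tert-butyldimethylsilyl)oxy]-2-[(4,4,5,5-tetramethyl-1,3,2-dioxaborolan-2-yl)methyl]pent-2-enoate | COC(=O)/C(CB1OC(C)(C)C(C)(C)O1)=C/CCO[Si](C)(C)C(C)(C)C | intermediate
19 | methyl (3S,4S,5E,9E,13E)-3-{2-[(tert-butyldimethylsilyl)oxy]ethyl}-14-iodo-6,10-dimethyl-2-methylidene-4-[(4,4,5,5-tetramethyl-1,3,2-dioxaborolan-2-yl)oxy]pentadeca-5,9,13-trienoate | C=C(C(=O)OC)[C@H](CCO[Si](C)(C)C(C)(C)C)[C@@H](OB1OC(C)(C)C(C)(C)O1)/C=C(\C)CC/C=C(\C)CC/C=C(\C)I | intermediate (not isolated)
20 | (4S,5S)-4-{2-[(tert-butyldimethylsilyl)oxy]ethyl}-5-[(1E,5E,9E)-10-iodo-2,6-dimethylundeca-1,5,9-trien-1-yl]-3-methylideneoxolan-2-one | C=C1C(=O)O[C@@H](/C=C(\C)CC/C=C(\C)CC/C=C(\C)I)[C@H]1CCO[Si](C)(C)C(C)(C)C | intermediate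
21 | (4S,5S)-4-{2-[(tert-butyldimethylsilyl)oxy]ethyl}-5-[(1E,5S,6S,9E)-5,6-epoxy-10-iodo-2,6-dimethylundeca-1,9-dien-1-yl]-3-methylideneoxolan-2-one | C=C1C(=O)O[C@@H](/C=C(\C)CC[C@@H]2O[C@@]2(C)CC/C=C(\C)I)[C@H]1CCO[Si](C)(C)C(C)(C)C | intermediate
22 | (4S,5S)-5-[(1E,5S,6S,9E)-5,6-epoxy-10-iodo-2,6-dimethylundeca-1,9-dien-1-yl]-4-(2-hydroxyethyl)-3-methylideneoxolan-2-one | C=C1C(=O)O[C@@H](/C=C(\C)CC[C@@H]2O[C@@]2(C)CC/C=C(\C)I)[C@H]1CCO | intermediate
23 | (4S,5S)-5-[(1E,5S,6S,9E)-5,6-epoxy-10-iodo-2,6-dimethylundeca-1,9-dien-1-yl]-3-methylidene-4-(2-oxoethyl)oxolan-2-one | C=C1C(=O)O[C@@H](/C=C(\C)CC[C@@H]2O[C@@]2(C)CC/C=C(\C)I)[C@H]1CC=O | intermediate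
24 | alkenylchromium dichloride of 23 (CrCl2 in place of iodine on C12) | C=C1C(=O)O[C@@H](/C=C(\C)CC[C@@H]2O[C@@]2(C)CC/C=C(\C)[Cr](Cl)Cl)[C@H]1CC=O | intermediate (not isolated)
25 | (1S,2S,3E,7S,8S,11E,13RS)-7,8-epoxy-13-hydroxycembra-3,11,15(17)-trien-16,2-olide | C=C1C(=O)O[C@H]2/C=C(\C)CC[C@@H]3O[C@@]3(C)CC/C=C(\C)C(O)C[C@@H]12 | intermediate
26 | (1S,2S,3E,7S,8R,11E,13RS)-8-hydroperoxy-7,13-dihydroxycembra-3,11,15(17)-trien-16,2-olide | C=C1C(=O)O[C@H]2/C=C(\C)CC[C@H](O)[C@](C)(OO)CC/C=C(\C)C(O)C[C@@H]12 | intermediate (not isolated)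
27 | (1S,2S,3E,7S,8R,11S,12E)-8,11-epidioxy-7-hydroxycembra-3,12,15(17)-trien-16,2-olide | C=C1C(=O)O[C@H]2/C=C(\C)CC[C@H](O)[C@@]3(C)CC[C@H](OO3)/C(C)=C/C[C@@H]12 | intermediate
28 | (1S,2S,3E,7S,8R,11S,12E)-7-acetoxy-8,11-epidioxycembra-3,12,15(17)-trien-16,2-olide (CNP0238885.7) | C=C1C(=O)O[C@H]2/C=C(\C)CC[C@H](OC(C)=O)[C@@]3(C)CC[C@H](OO3)/C(C)=C/C[C@@H]12 | target

**Totals**

Total step count: 19. Longest linear sequence: 16 steps (steps 1–9, then 13–19, from farnesol).

**Steps most likely to fail**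

Step 18 (proposed method). The two alkylations of H2O2 may not mesh. The epoxide should be perhydrolysed quickly, but ionisation at C13 may be too slow under acid mild enough for the allylic lactone. The allyl cation may be trapped by the freed C7 hydroxyl (cyclic ether formation), at C13 or from the wrong face. Allylic hydroperoxides may also be lost by acid-induced Hock-type cleavage. The fallback uses known reaction types in separate operations and makes the allylic C–O bond before the C7 hydroxyl exists. It sets out from 25, whose C13 hydroxyl is exchanged for bromide (CBr4, PPh3, 2,6-lutidine, CH2Cl2, −20 °C) to give (1S,2S,7S,8S)-13-bromo-7,8-epoxycembra-3,11,15(17)-trien-16,2-olide F1, used together with its allylic isomer. Silver-assisted perhydrolysis of the allylic bromide (AgO2CCF3, ethereal H2O2, 2,6-di-tert-butylpyridine, −20 °C), the established route from allylic bromides to allylic hydroperoxides, should then give (1S,2S,7S,8S,11S,12E)-7,8-epoxy-11-hydroperoxycembra-3,12,15(17)-trien-16,2-olide F2 after separation from its isomers, the buffered epoxide staying closed. F2 is finally closed by the known acid-catalysed 6-exo opening of an epoxide by a hydroperoxide (camphorsulfonic acid, CH2Cl2, 0 °C), with inversion at C8, which returns to the route at 27.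

Step 13. The ester-bearing boronate is a weak nucleophile, so the acid-catalysed addition may stall or proceed with poor facial discrimination on the trisubstituted enal. Long acid contact may also ionise the C2 carbinol (allylic, with a tertiary allyl terminus) and erode the cis relationship during lactonisation. The fallback replaces allylboration by a ligand-controlled chromium-catalysed allylation and sets out from 16. Bromination with allylic shift (NBS, Me2S, CH2Cl2, 0 °C) should give methyl (2Z)-2-(bromomethyl)-5-[(tert-butyldimethylsilyl)oxy]pent-2-enoate F3. A catalytic asymmetric Nozaki–Hiyama allylation of enal 13 with F3 (CrCl2 10 mol %, chiral carbazole bis(oxazoline) ligand, Mn powder, TMSCl, THF, rt; the vinyl iodide is inert to CrCl2 without nickel) should give the silylated syn adduct methyl (3S,4S,5E,9E,13E)-3-{2-[(tert-butyldimethylsilyl)oxy]ethyl}-14-iodo-6,10-dimethyl-2-methylidene-4-[(trimethylsilyl)oxy]pentadeca-5,9,13-trienoate F4. The syn course is expected from an allylchromium in which the chain stays cis to the metal-bearing CH2, and the ligand enantiomer would be chosen for 3S,4S. Mild acid (PPTS, MeOH–CH2Cl2) removes the trimethylsilyl group and lactonises, returning to the route at 20.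

Step 14. The dioxirane may lose site selectivity (oxidation at iodine or epoxidation of C3=C4), and the methylene lactone may suffer conjugate addition or hydrolysis at the pH the ketone catalyst needs. The fallback introduces the epoxide earlier, where neither the acrylate nor the lactone exists and the only other nucleophilic alkene is deactivated by the allylic silyl ether. It sets out from 11: the same asymmetric epoxidation should give tert-butyl{[(2E,6S,7S,10E)-6,7-epoxy-11-iodo-3,7-dimethyldodeca-2,10-dien-1-yl]oxy}diphenylsilane F5. TBAF then gives (2E,6S,7S,10E)-6,7-epoxy-11-iodo-3,7-dimethyldodeca-2,10-dien-1-ol F6, and MnO2 gives (2E,6S,7S,10E)-6,7-epoxy-11-iodo-3,7-dimethyldodeca-2,10-dienal F7. Allylboration of F7 with 18 under the conditions of step 13 should pass through the epoxy borate adduct F8 and lactonise, rejoining the route at 21; the phosphoric acid would be kept dry and free of nucleophiles so that the epoxide stays closed.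

Further compounds
F1 | step 18 | (1S,2S,3E,7S,8S,11E,13RS)-13-bromo-7,8-epoxycembra-3,11,15(17)-trien-16,2-olide | C=C1C(=O)O[C@H]2/C=C(\C)CC[C@@H]3O[C@@]3(C)CC/C=C(\C)C(Br)C[C@@H]12
F2 | step 18 | (1S,2S,3E,7S,8S,11S,12E)-7,8-epoxy-11-hydroperoxycembra-3,12,15(17)-trien-16,2-olide | C=C1C(=O)O[C@H]2/C=C(\C)CC[C@@H]3O[C@@]3(C)CC[C@H](OO)/C(C)=C/C[C@@H]12
F3 | step 13 | methyl (2Z)-2-(bromomethyl)-5-[(tert-butyldimethylsilyl)oxy]pent-2-enoate | COC(=O)/C(CBr)=C/CCO[Si](C)(C)C(C)(C)C
F4 | step 13 | methyl (3S,4S,5E,9E,13E)-3-{2-[(tert-butyldimethylsilyl)oxy]ethyl}-14-iodo-6,10-dimethyl-2-methylidene-4-[(trimethylsilyl)oxy]pentadeca-5,9,13-trienoate | C=C(C(=O)OC)[C@H](CCO[Si](C)(C)C(C)(C)C)[C@@H](O[Si](C)(C)C)/C=C(\C)CC/C=C(\C)CC/C=C(\C)I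
F5 | step 14 | tert-butyl{[(2E,6S,7S,10E)-6,7-epoxy-11-iodo-3,7-dimethyldodeca-2,10-dien-1-yl]oxy}diphenylsilane | CC(C)(C)[Si](c1ccccc1)(c1ccccc1)OC/C=C(\C)CC[C@@H]2O[C@@]2(C)CC/C=C(\C)I
F6 | step 14 | (2E,6S,7S,10E)-6,7-epoxy-11-iodo-3,7-dimethyldodeca-2,10-dien-1-ol | OC/C=C(\C)CC[C@@H]1O[C@@]1(C)CC/C=C(\C)I
F7 | step 14 | (2E,6S,7S,10E)-6,7-epoxy-11-iodo-3,7-dimethyldodeca-2,10-dienal | O=C/C=C(\C)CC[C@@H]1O[C@@]1(C)CC/C=C(\C)I
F8 | step 14 | methyl (3S,4S,5E,9S,10S,13E)-3-{2-[(tert-butyldimethylsilyl)oxy]ethyl}-9,10-epoxy-14-iodo-6,10-dimethyl-2-methylidene-4-[(4,4,5,5-tetramethyl-1,3,2-dioxaborolan-2-yl)oxy]pentadeca-5,13-dienoate | C=C(C(=O)OC)[C@H](CCO[Si](C)(C)C(C)(C)C)[C@@H](OB1OC(C)(C)C(C)(C)O1)/C=C(\C)CC[C@@H]2O[C@@]2(C)CC/C=C(\C)I
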